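## Assumptions
- The target has no stereocentres, so "single enantiomer" is trivially met. The only stereo-element is the ring C3=C4 alkene, which is fixed by the pyran ring.
- 2,4,6-Trihydroxybenzaldehyde and 2,4-dihydroxyphenylacetic acid are taken as commercial.
- In Step 1, the para OH is assumed to be the most acidic OH and to be mono-protected selectively.

## Retrosynthetic overview
1. The target is a 3-aryl-2H-chromene (isoflav-3-ene). The last ring-forming step is cyclodehydration of a (Z)-o-hydroxycinnamyl alcohol, and the last step is global MOM removal.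
2. The (Z)-alkene comes from DIBAL/Luche reduction of a 3-arylcoumarin, whose cis-locked C3=C4 guarantees the geometry needed for ring closure.
3. The 6-prenyl group is installed by a 5-OH-directed ortho C–H prenylation on the coumarin (the proposed new step, with C4a blocking the other ortho site). The 5-OH is then methylated.
4. The coumarin ring is formed first, by Perkin condensation of the symmetrical 4-MOM-phloroglucinaldehyde with a bis-MOM-protected 2,4-dihydroxyphenylacetic acid. Symmetry makes lactonisation unambiguous. Ring order: lactone, then prenylation, then pyran.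

## Route

**Step 1**
Reactants: 1 (2,4,6-trihydroxybenzaldehyde); 2 (chloromethyl methyl ether)
Product: 3 (2,6-dihydroxy-4-(methoxymethoxy)benzaldehyde)
Conditions: 2 (1.0 equiv), i-Pr2NEt, CH2Cl2/DMF, 0 °C
Reagents that add atoms: MOMCl, ClCOC
Why: Williamson-type MOM etherification; the para OH is the most acidic and non-chelated, so it reacts first and leaves a symmetrical 2,6-diol.

**Step 2**
Reactants: 4 (2,4-dihydroxyphenylacetic acid); 2 (MOMCl, 3.6 equiv)
Product: 5 (methoxymethyl 2-[2,4-bis(methoxymethoxy)phenyl]acetate)
Conditions: 2, i-Pr2NEt, CH2Cl2, 0 °C → 25 °C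
Reagents that add atoms: MOMCl, ClCOC
Why: Exhaustive MOM protection of both phenols and the carboxylic acid, so that the aryl OHs cannot interfere in the Perkin step.

**Step 3**
Reactants: 5; 6 (lithium hydroxide)
Product: 7 (2-[2,4-bis(methoxymethoxy)phenyl]acetic acid)
Conditions: 6 (3 equiv), THF/H2O 3:1, 25 °C; then aqueous citric acid to pH 4
Reagents that add atoms: LiOH, [Li+].[OH-] (the hydroxide oxygen ends up in the acid)
Why: Saponification cleaves the labile MOM ester selectively, and aryl MOM ethers are base-stable.

**Step 4**
Reactants: 3; 7; 8 (acetic anhydride)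
Product: 9 (5-acetoxy-7-(methoxymethoxy)-3-[2,4-bis(methoxymethoxy)phenyl]-2H-chromen-2-one)
Conditions: 8, Et3N, 120 °C, 16 h
Reagents that add atoms: Ac2O, CC(=O)OC(C)=O (its acetyl group caps the second OH as OAc)
Why: Perkin condensation forms the α-aryl-cinnamate with the A ring cis to CO2H, which lactonises onto either of the two equivalent ortho OH groups and gives one coumarin; no stereocentre is formed.

**Step 5**
Reactants: 9
Product: 10 (5-hydroxy-7-(methoxymethoxy)-3-[2,4-bis(methoxymethoxy)phenyl]-2H-chromen-2-one)
Conditions: K2CO3 (1.2 equiv), MeOH/THF 1:1, 0 °C, 20 min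
Reagents that add atoms: none
Why: Aryl acetate methanolysis is much faster than opening of the coumarin lactone at 0 °C, so the 5-OH is freed selectively.

**Step 6**
Reactants: 10; 11 (prenyl bromide)
Product: 12 (5-hydroxy-6-(3-methylbut-2-enyl)-7-(methoxymethoxy)-3-[2,4-bis(methoxymethoxy)phenyl]-2H-chromen-2-one)
Conditions: MgBr2·OEt2 (1.5 equiv), i-Pr2NEt (1.5 equiv), toluene/THF 10:1, 25 °C, 30 min; then 11 (1.2 equiv), 60 °C, 12 h
Reagents that add atoms: prenyl bromide, CC(C)=CCBr
Why: Proposed new method: the Mg/amine pair makes ArO–MgBr without any carbanion-type base, so the lactone and C3=C4 acceptor survive. In toluene the tight O–Mg contact pair blocks O-alkylation and holds the prenyl bromide through Mg···Br in a six-membered ion-pair collapse at C6, the only free ortho carbon (C4a is blocked). The electron-rich para position C8 is too distant from Mg to react, and SN2-type attack at the prenyl CH2 gives linear prenyl. The closest known reactions are magnesium-phenoxide ortho-C-allylation, Casiraghi ortho-hydroxyalkylation and boron-templated Sugasawa ortho-acylation; here they are applied to a hindered, doubly oxygen-flanked site on a coumarin with a competing para position.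

**Step 7**
Reactants: 12; 13 (iodomethane)
Product: 14 (5-methoxy-6-prenyl-7-(methoxymethoxy)-3-[2,4-bis(methoxymethoxy)phenyl]-2H-chromen-2-one)
Conditions: 13 (3 equiv), K2CO3, DMF, 25 °C, 6 h
Reagents that add atoms: MeI, CI
Why: Williamson O-methylation of the only free phenol, the hindered 5-OH, installs the 5-OMe of the target.

**Step 8**
Reactants: 14
Product: 15 ((Z)-2-[3-hydroxy-2-(2,4-bis(methoxymethoxy)phenyl)prop-1-en-1-yl]-3-methoxy-4-prenyl-5-(methoxymethoxy)phenol)
Conditions: DIBAL-H (3 equiv), CH2Cl2, −78 °C, 2 h; then MeOH, CeCl3·7H2O, NaBH4, 0 °C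
Reagents that add atoms: none (hydride only)
Why: DIBAL reduces the lactone to the lactol (hydroxy-enal), and Luche 1,2-reduction gives the allylic alcohol; the Z geometry is inherited from the cis-locked coumarin C3=C4, so no new stereocentre arises.

**Step 9**
Reactants: 15
Product: 16 (3-[2,4-bis(methoxymethoxy)phenyl]-5-methoxy-7-(methoxymethoxy)-6-prenyl-2H-chromene)
Conditions: PPh3 (1.5 equiv), DIAD (1.5 equiv), THF, 0 °C → 25 °C
Reagents that add atoms: none
Why: Intramolecular Mitsunobu etherification of the phenol onto the primary allylic alcohol closes the six-membered pyran; the Z alkene places the CH2OH next to the phenol.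

**Step 10**
Reactants: 16
Product: 17 (dehydroglyasperin C)
Conditions: TMSOTf (6 equiv), 2,2'-bipyridyl (9 equiv), MeCN, 0 °C → 25 °C; then H2O
Reagents that add atoms: none
Why: Fujioka-type mild deprotection of aromatic MOM ethers proceeds via pyridinium intermediates under near-neutral conditions, so the acid-sensitive 7-oxygenated 2H-chromene and the prenyl alkene are preserved.

## Compound list
1 | 2,4,6-trihydroxybenzaldehyde | O=Cc1c(O)cc(O)cc1O | starting material
2 | chloromethyl methyl ether (MOMCl) | ClCOC | starting material (reagent)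
3 | 2,6-dihydroxy-4-(methoxymethoxy)benzaldehyde | O=Cc1c(O)cc(OCOC)cc1O | intermediate
4 | 2,4-dihydroxyphenylacetic acid | OC(=O)Cc1ccc(O)cc1O | starting material
5 | methoxymethyl 2-[2,4-bis(methoxymethoxy)phenyl]acetate | COCOC(=O)Cc1ccc(OCOC)cc1OCOC | intermediate
6 | lithium hydroxide | [Li+].[OH-] | starting material (reagent)
7 | 2-[2,4-bis(methoxymethoxy)phenyl]acetic acid | OC(=O)Cc1ccc(OCOC)cc1OCOC | intermediate
8 | acetic anhydride | CC(=O)OC(C)=O | starting material (reagent)
9 | 5-acetoxy-7-(methoxymethoxy)-3-[2,4-bis(methoxymethoxy)phenyl]coumarin | CC(=O)Oc1cc(OCOC)cc2oc(=O)c(-c3ccc(OCOC)cc3OCOC)cc12 | intermediate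
10 | 5-hydroxy-7-(methoxymethoxy)-3-[2,4-bis(methoxymethoxy)phenyl]coumarin | Oc1cc(OCOC)cc2oc(=O)c(-c3ccc(OCOC)cc3OCOC)cc12 | intermediate
11 | prenyl bromide (1-bromo-3-methylbut-2-ene) | CC(C)=CCBr | starting material (reagent)
12 | 5-hydroxy-6-prenyl-7-(methoxymethoxy)-3-[2,4-bis(methoxymethoxy)phenyl]coumarin | Oc1c(CC=C(C)C)c(OCOC)cc2oc(=O)c(-c3ccc(OCOC)cc3OCOC)cc12 | intermediate
13 | iodomethane | CI | starting material (reagent)
14 | 5-methoxy-6-prenyl-7-(methoxymethoxy)-3-[2,4-bis(methoxymethoxy)phenyl]coumarin | COc1c(CC=C(C)C)c(OCOC)cc2oc(=O)c(-c3ccc(OCOC)cc3OCOC)cc12 | intermediate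
15 | (Z)-allylic alcohol phenol (ring-opened reduction product of 14) | Oc1cc(OCOC)c(CC=C(C)C)c(OC)c1/C=C(\CO)c1ccc(OCOC)cc1OCOC | intermediate
16 | tris-MOM 3-aryl-2H-chromene | COc1c(CC=C(C)C)c(OCOC)cc2OCC(c3ccc(OCOC)cc3OCOC)=Cc12 | intermediate
17 | dehydroglyasperin C | COc1c2c(cc(O)c1CC=C(C)C)OCC(c1ccc(O)cc1O)=C2 | target

## Totals
- Total steps: 10.
- Longest linear sequence: 9 steps, from 4 through Steps 2–10.

## Three steps most likely to fail
1. **Step 6 (proposed new C6-selective ortho-prenylation).** Risks are O-prenylation, C8 (para) attack and reverse-prenyl formation.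
   Fallback (known chemistry, different approach): O-allylate the 5-OH of 10 (allyl bromide, K2CO3). Run an aromatic Claisen rearrangement (PhNEt2, 210 °C, microwave), which is forced to C6 because C4a is blocked. Then convert the allyl group to prenyl by cross-metathesis with excess 2-methyl-2-butene (Hoveyda–Grubbs II), and continue with Step 7.
2. **Step 4 (Perkin on the deactivated, electron-rich aldehyde 3).** Yields may be low.
   Fallback: change the bond construction. Form a 3-bromocoumarin by reacting aldehyde 3 with (bromo)(ethoxycarbonyl)methylenetriphenylphosphorane, then lactonise. Couple the 3-bromocoumarin with 2,4-bis(MOMO)phenylboronic acid (Pd(PPh3)4, K3PO4) to give 10.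
3. **Step 9 (Mitsunobu cyclodehydration).** Risks are o-quinone-methide side reactions and intermolecular coupling.
   Fallback: DIBAL reduction of 14 at −78 °C stops at the lactol. Deoxygenate the lactol with Et3SiH/BF3·OEt2 at −78 °C via the benzopyrylium ion, with hydride delivered at C2, to give 16 directly. The 4H-chromene isomer would need to be removed.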